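## The problem

Target 21 is a 2,6-cis-disubstituted oxan-4-one. Its ring oxygen O1 joins two secondary carbinol carbons: C2, which carries the guaiacyl ring A, and C6, which carries the side chain C1'(OH)–C2'H2–ring B. The ketone at C4 lies between two nearly equivalent methylene groups, C3 and C5, so any late oxidation would face a regiochemical choice. There are three stereocentres, C2 (S), C6 (R) and C1' (S). C6 and C1' form a contiguous erythro dioxygenated pair and must be fixed together in absolute terms, because nothing installed later can correct C1'. C2 relates to C6 only across O1; the cis (diequatorial) arrangement is the thermodynamic one, so C6 could steer C2 by ring opening and re-closure, but setting C2 deliberately is safer. The molecule tolerates little: the ketone is β-alkoxy on both sides (retro-oxa-Michael), the C2–O1 bond is benzylic to an electron-rich arene (acid ionisation, hydrogenolysis), and two phenols and a secondary alcohol need protection that can be removed without harming either. The enabling feature is that the C3–C4 bond adjoins the carbonyl carbon. If O1 already links C2 and C6 in an open-chain ether, a vinyl group on C2 and a 2-silyloxyallyl group on C6 hold exactly the atoms for a metathesis that closes C3=C4, delivering the ring and the C4 oxygen in one event.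

## Retrosynthesis

**21 ⇐ 20 ⇐ 19.** The three O–CH2Ph bonds of 20 are cut last, and the ketone of 20 is traced to the cyclic silyl enol ether 19 (O–Si cleavage, protonation at C3). Benzyl is used on all three hydroxyls so that one hydrogenolysis ends the synthesis. On the C1' oxygen it has a second role: unlike a silyl group it cannot migrate to the neighbouring C6 alkoxide that the ether-forming step requires. The forward steps must leave the benzylic C2–O1 bond and the β-alkoxy ketone alone.

**19 ⇐ 18.** The C3=C4 double bond is cut, giving the acyclic bis-secondary ether 18 with a vinyl group on C2 and a 2-(triethylsilyloxy)allyl group on C6. Closing O1–C2 instead (oxa-Michael or cation capture) would leave C2 to ring thermodynamics and expose the benzylic ether to acid or base. Closing C3=C4 as a plain alkene would bring back a regioselective oxidation at C4. Precursor 18 is open-chain, already holds all three stereocentres, and asks only for ring closure under neutral conditions.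

**18 ⇐ 17 ⇐ 16 ⇐ 15.** These are functional-group changes at C4. The enol ether comes from methyl ketone 17 by kinetic silylation at the methyl group, and 17 comes from terminal alkyne 16, obtained from its C-silylated form 15. The alkyne is carried because a free β-alkoxy ketone would not survive the alkoxide chemistry that makes the ether, whereas a silyl-capped alkyne does. The forward steps must hydrate with Markovnikov regiochemistry and silylate at the terminal position only.

**15 ⇐ 12 + 4.** The O1–C2 bond is cut, dividing the molecule into the ring B alcohol 12 (holding C6 and C1') and the ring A cinnamyl carbonate 4. Cutting O1–C6 instead would need displacement at a hindered secondary carbon next to a benzyloxy group. Allylic substitution at the aryl-bearing terminus of a cinnamyl unit is the forward reaction. It must be branched-selective and must fix C2 by catalyst control, independent of the stereocentres in 12.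

**4 ⇐ 3 ⇐ 2 ⇐ 1.** The carbonate is traced through cinnamyl alcohol 3 and the doubly benzylated ester 2 to ferulic acid 1, which already has ring A, its oxygenation and the E-alkene. Only protection, reduction and activation are required.

**12 ⇐ 9 + 10 (through 11).** The C4–C5 bond is cut between the terminal carbon of epoxide 9 and the acetylide 11 derived from ethynyltrimethylsilane 10. Attack at the unsubstituted epoxide carbon does not touch C6, so both stereocentres of 9 pass unchanged into 12.

**9 ⇐ 8 ⇐ 7.** After removal of the benzyl group, epoxy alcohol 8 is traced to racemic allylic alcohol 7 by an asymmetric epoxidation run as a kinetic resolution. This sets C6 and C1' together with the required erythro relationship from a trivially made racemate. The cost is that at most half of 7 is used.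

**7 ⇐ 6 ⇐ 5.** The C1'–C6 bond is cut (vinyl addition to aldehyde 6), and 6 is the oxidation product of the commercial alcohol 5, which supplies ring B already protected.

## Roads not taken

**Alternative 1:** The cut removes C2–C3 and C5–C6 together. Furan A1 supplies C2, C6 and O1; the oxyallyl cation released by reductive dehalogenation of 1,1,3,3-tetrabromoacetone A2 supplies C3–C4–C5. A [4+3] cycloaddition followed by reductive removal of the remaining bromine atoms gives meso-8-oxabicyclo[3.2.1]oct-6-en-3-one A3.
- Merits: two carbon–carbon bonds, the ring, the C4 ketone and a guaranteed 2,6-cis relationship arrive in one or two operations from commodity chemicals. In speed to the core and certainty of the cis geometry this road beats the chosen plan.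
- Weak points: A3 is meso and carries only a two-carbon bridge on C2 and C6. Cleaving the bridge leaves a one-carbon oxygenated substituent on each position, but C2 of 21 bears ring A directly. One carbon must therefore be excised and replaced by an aryl group at an α-oxygenated centre. The other must be extended to the C1' carbinol by 1,2-induction from C6 alone. The meso compound also has to be desymmetrised to reach a single enantiomer.
- Comparison: the chosen plan is slower to the ring, but it installs both substituents and all absolute stereochemistry before closure, so nothing has to be removed or desymmetrised afterwards.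

**Alternative 2:** The cut is C5–C6. The lactone (5R,6R)-5-[4-(benzyloxy)-3-methoxyphenyl]-6-ethenyl-1,4-dioxan-2-one A4 is converted into its silyl ketene acetal, which undergoes Ireland–Claisen rearrangement. The vinyl terminus bonds to the glycolate α-carbon as the allylic ester C–O bond breaks, contracting the ring to the cis acid A5, (2R,6S)-6-[4-(benzyloxy)-3-methoxyphenyl]-3,6-dihydro-2H-pyran-2-carboxylic acid.
- Merits: the rearrangement creates C6 with its configuration transferred from C2 through a constrained cyclic transition state. The ring stereochemistry is thus made in the key step, which the chosen plan does not do.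
- Weak points: A5 has a bare C3=C4 alkene, so the C4 oxygen still requires a regioselective oxidation. C1' is only a carboxyl carbon, so ring B and the C1' configuration must be added afterwards by 1,2-induction from C6. Lactone A4 itself needs an enantioenriched threo aryl/vinyl diol unit whose benzylic, allylic C–O bond is ionisable.
- Comparison: the chosen plan sets C1' and C6 together in one resolution step and carries the C4 oxygen through the ring closure. In exchange it needs a catalyst-controlled etherification to set C2.

**Alternative 3:** The cuts are C3–C4 and C4–C5 at the carbonyl carbon, introduced as the dithiane carbon of 2-(tert-butyldimethylsilyl)-1,3-dithiane A6. Its anion opens ring A epoxide A7 at the methylene carbon, a 1,4-Brook rearrangement moves silicon to the new C2 alkoxide, and the regenerated dithiane anion opens epoxide 9. The product is the open-chain dithiane A8 with C2 silyloxy (both epimers), free C6 hydroxyl and C1' benzyl ether.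
- Merits: this is the most convergent plan. Three components and two carbon–carbon bonds come together in one flask, epoxide 9 is shared with the chosen route, and C2 need not be controlled if the ring is later closed under thermodynamic control through the aryl enone. In step economy it is likely better than the chosen plan.
- Weak points: the electron-rich aryl epoxide A7 is prone to benzylic opening and rearrangement. The second alkylation joins a hindered, β-silyloxy dithiane anion to a substituted epoxide and relies on a strongly coordinating phosphoramide co-solvent. Unmasking the dithiane needs alkylating or oxidising reagents in the presence of three electron-rich arenes. The final cis selectivity depends on an elimination and re-addition sequence that can also eliminate on the C6 side.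
- Comparison: the chosen plan is longer, but C2 is set by a catalyst and never passes through an enone, and the ring closure is neutral and leaves no sulfur to remove.

Key step: step 13

Assumption: the (Sa,Sc,Sc) enantiomer of the binaphthol-derived N,N-bis(1-phenylethyl)phosphoramidite (L) is taken to give the (S)-configured ether carbon in step 9, following the facial preference of this catalyst family with aryl-substituted allyl carbonates and oxygen nucleophiles; if the sense is the reverse, the mirror-image ligand is used and nothing else changes.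

## Route

Step 1
Reactants: 1 ferulic acid
Product: 2 benzyl (2E)-3-[4-(benzyloxy)-3-methoxyphenyl]prop-2-enoate
Conditions: BnBr (2.3 equiv), K2CO3 (2.5 equiv), DMF, 60 °C
Reagents that add atoms: benzyl bromide, BrCc1ccccc1
Why: Carboxylate and phenoxide are both alkylated under carbonate conditions (Williamson etherification with concurrent ester formation); the E-alkene is untouched.

Step 2
Reactants: 2 benzyl (2E)-3-[4-(benzyloxy)-3-methoxyphenyl]prop-2-enoate
Product: 3 (2E)-3-[4-(benzyloxy)-3-methoxyphenyl]prop-2-en-1-ol
Conditions: i-Bu2AlH (2.5 equiv), CH2Cl2, −78 °C; aq. potassium sodium tartrate work-up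
Reagents that add atoms: none
Why: 1,2-Reduction of the unsaturated ester by the aluminium hydride at low temperature gives the allylic alcohol without conjugate reduction; the aryl benzyl ether is inert and benzyl alcohol is the only organic co-product.

Step 3
Reactants: 3 (2E)-3-[4-(benzyloxy)-3-methoxyphenyl]prop-2-en-1-ol
Product: 4 tert-butyl (2E)-3-[4-(benzyloxy)-3-methoxyphenyl]prop-2-en-1-yl carbonate
Conditions: Boc2O (1.3 equiv), Bu4NHSO4 (cat.), 30% aq. NaOH, CH2Cl2, 0 °C to rt
Reagents that add atoms: di-tert-butyl dicarbonate, CC(C)(C)OC(=O)OC(=O)OC(C)(C)C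
Why: O-Acylation of the primary allylic alcohol under phase-transfer conditions; the tert-butyl carbonate is chosen because its leaving group breaks down to CO2 and the poorly nucleophilic tert-butoxide, which should not compete with the alkoxide in step 9.

Step 4
Reactants: 5 2-[4-(benzyloxy)phenyl]ethanol
Product: 6 2-[4-(benzyloxy)phenyl]acetaldehyde
Conditions: Dess–Martin periodinane (1.2 equiv), CH2Cl2, 0 °C to rt; used crude
Reagents that add atoms: none
Why: Dess–Martin oxidation stops at the aldehyde under near-neutral conditions, which limits aldol self-condensation of the enolisable arylacetaldehyde.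

Step 5
Reactants: 6 2-[4-(benzyloxy)phenyl]acetaldehyde
Product: 7 rac-1-[4-(benzyloxy)phenyl]but-3-en-2-ol
Conditions: CH2=CHMgBr (1.3 equiv), THF, −78 to 0 °C
Reagents that add atoms: vinylmagnesium bromide, C=C[Mg]Br
Why: Grignard 1,2-addition at low temperature outruns enolisation and forms the C1'–C6 bond; the carbinol is made racemic on purpose because step 6 resolves it.

Step 6
Reactants: 7 rac-1-[4-(benzyloxy)phenyl]but-3-en-2-ol
Product: 8 (1S)-2-[4-(benzyloxy)phenyl]-1-[(2R)-oxiran-2-yl]ethan-1-ol
Conditions: Ti(OiPr)4 (0.2 equiv), L-(+)-DIPT (0.25 equiv), t-BuOOH (0.45 equiv), 4 Å MS, CH2Cl2, −20 °C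
Reagents that add atoms: tert-butyl hydroperoxide, CC(C)(C)OO
Why: Sharpless kinetic resolution: with L-(+)-tartrate the (S)-enantiomer of 7 is epoxidised much faster than its antipode and on the face the tartrate dictates, giving the erythro epoxy alcohol and setting C1' (S) and C6 (R) together; the slow (R)-enantiomer of 7 stays behind with substoichiometric oxidant and is removed by chromatography.

Step 7
Reactants: 8 (1S)-2-[4-(benzyloxy)phenyl]-1-[(2R)-oxiran-2-yl]ethan-1-ol
Product: 9 (2R)-2-[(1S)-1-(benzyloxy)-2-[4-(benzyloxy)phenyl]ethyl]oxirane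
Conditions: NaH (1.2 equiv), BnBr (1.2 equiv), Bu4NI (cat.), THF, 0 °C to rt
Reagents that add atoms: benzyl bromide, BrCc1ccccc1
Why: Williamson etherification of the secondary hydroxyl in an aprotic medium, where O-benzylation should outpace Payne rearrangement of the epoxy alkoxide; neither stereocentre is involved.

Step 8
Reactants: 10 ethynyltrimethylsilane; 9 (2R)-2-[(1S)-1-(benzyloxy)-2-[4-(benzyloxy)phenyl]ethyl]oxirane
Product: 12 (2S,3R)-2-(benzyloxy)-1-[4-(benzyloxy)phenyl]-6-(trimethylsilyl)hex-5-yn-3-ol, via lithium (trimethylsilyl)acetylide 11 (not isolated)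
Conditions: 10 (2 equiv), n-BuLi (2 equiv), THF, −78 °C; then 9, BF3·OEt2 (2 equiv), −78 °C
Reagents that add atoms: none
Why: BF3-promoted opening of the terminal epoxide by the lithium acetylide (Yamaguchi–Hirao alkynylation) occurs at the unsubstituted carbon, forming C4–C5 and leaving the C6 configuration untouched; the silyl cap keeps the alkyne C–H out of step 9.

Step 9
Reactants: 12 (2S,3R)-2-(benzyloxy)-1-[4-(benzyloxy)phenyl]-6-(trimethylsilyl)hex-5-yn-3-ol; 4 tert-butyl (2E)-3-[4-(benzyloxy)-3-methoxyphenyl]prop-2-en-1-yl carbonate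
Product: 15 trimethyl[(4R,5S)-5-(benzyloxy)-4-{[(1S)-1-[4-(benzyloxy)-3-methoxyphenyl]prop-2-en-1-yl]oxy}-6-[4-(benzyloxy)phenyl]hex-1-yn-1-yl]silane, via lithium alkoxide ROLi 13 (not isolated), via copper alkoxide ROCu 14 (not isolated)
Conditions: n-BuLi (1.0 equiv), THF, 0 °C; CuI (1.0 equiv), rt; then 4 (1.2 equiv), [Ir(cod)Cl]2 (2 mol%), (Sa,Sc,Sc)-L (4 mol%), THF, rt
Reagents that add atoms: none
Why: Iridium-catalysed branched-selective allylic etherification (R in 13 and 14 is the carbon skeleton of 12): the iridium–phosphoramidite complex ionises 4 with loss of CO2 and tert-butoxide, and the copper alkoxide attacks the aryl-bearing terminus of the allyl ligand. The ligand, not the stereocentres of 12, fixes the face of attack and so sets C2 as (S); any minor enantiomer of 12 left from step 6 emerges as a separable diastereomer.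

Step 10
Reactants: 15 trimethyl[(4R,5S)-5-(benzyloxy)-4-{[(1S)-1-[4-(benzyloxy)-3-methoxyphenyl]prop-2-en-1-yl]oxy}-6-[4-(benzyloxy)phenyl]hex-1-yn-1-yl]silane
Product: 16 1-(benzyloxy)-4-[(1S)-1-{[(2S,3R)-2-(benzyloxy)-1-[4-(benzyloxy)phenyl]hex-5-yn-3-yl]oxy}prop-2-en-1-yl]-2-methoxybenzene
Conditions: K2CO3 (0.3 equiv), MeOH, rt
Reagents that add atoms: none
Why: Base-catalysed methanolysis of the alkynyl C–Si bond (protodesilylation); ethers, alkenes and the doubly activated allylic ether are inert to it.

Step 11
Reactants: 16 1-(benzyloxy)-4-[(1S)-1-{[(2S,3R)-2-(benzyloxy)-1-[4-(benzyloxy)phenyl]hex-5-yn-3-yl]oxy}prop-2-en-1-yl]-2-methoxybenzene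
Product: 17 (4R,5S)-5-(benzyloxy)-4-{[(1S)-1-[4-(benzyloxy)-3-methoxyphenyl]prop-2-en-1-yl]oxy}-6-[4-(benzyloxy)phenyl]hexan-2-one
Conditions: Ph3PAuNTf2 (3 mol%), MeOH–H2O (10:1), rt to 40 °C
Reagents that add atoms: water, O
Why: Gold-catalysed Markovnikov hydration of the terminal alkyne gives the methyl ketone without added Brønsted acid, which the ionisable 1-arylallyl ether should tolerate; in aqueous methanol the solvent is expected to capture the activated alkyne faster than the alkenes or ether oxygens in the molecule.

Step 12
Reactants: 17 (4R,5S)-5-(benzyloxy)-4-{[(1S)-1-[4-(benzyloxy)-3-methoxyphenyl]prop-2-en-1-yl]oxy}-6-[4-(benzyloxy)phenyl]hexan-2-one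
Product: 18 {[(4R,5S)-5-(benzyloxy)-4-{[(1S)-1-[4-(benzyloxy)-3-methoxyphenyl]prop-2-en-1-yl]oxy}-6-[4-(benzyloxy)phenyl]hex-1-en-2-yl]oxy}triethylsilane
Conditions: Et3SiCl (1.5 equiv), Et3N (2 equiv), THF, −78 °C; LiN(SiMe3)2 (1.2 equiv) added slowly; cold NaHCO3 work-up
Reagents that add atoms: chlorotriethylsilane, CC[Si](Cl)(CC)CC
Why: Kinetic deprotonation of the methyl ketone at the unhindered methyl group with immediate O-silylation by the chlorosilane already in the flask (internal quench) gives the 2-silyloxy-1-alkene; this leaves no time for proton transfer to the internal position, from which the β-alkoxide would be expelled.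

Step 13
Reactants: 18 {[(4R,5S)-5-(benzyloxy)-4-{[(1S)-1-[4-(benzyloxy)-3-methoxyphenyl]prop-2-en-1-yl]oxy}-6-[4-(benzyloxy)phenyl]hex-1-en-2-yl]oxy}triethylsilane
Product: 19 {[(2R,6S)-2-[(1S)-1-(benzyloxy)-2-[4-(benzyloxy)phenyl]ethyl]-6-[4-(benzyloxy)-3-methoxyphenyl]-3,6-dihydro-2H-pyran-4-yl]oxy}triethylsilane
Conditions: second-generation Grubbs catalyst (H2IMes)(PCy3)Cl2Ru=CHPh (5–10 mol%), degassed toluene, high dilution, 60 °C
Reagents that add atoms: none
Why: This is a ring-closing olefin metathesis of an acyclic silyl enol ether with a terminal alkene, a known way to cyclic silyl enol ethers. The ruthenium benzylidene first exchanges with the monosubstituted vinyl group on C2, the most accessible alkene, placing an alkylidene on C3. That alkylidene adds across the 1,1-disubstituted enol ether C4=CH2 with ruthenium bonding to the terminal CH2, and cycloreversion of the ruthenacyclobutane releases the C3=C4 bond and Ru=CH2, which carries the cycle with loss of ethylene. The ring closed is the six-membered dihydropyran O1–C2–C3=C4–C5–C6, an unstrained closure with the new double bond endocyclic. No stereocentre is created; C2, C6 and C1' pass through unchanged, and the 2,6-cis relationship is the one built into ether 18. The step needs initiation at the vinyl group and cyclisation over oligomerisation: the bulky silyloxy group and 1,1-disubstitution keep the catalyst off the enol ether, and dilution plus six-membered ring formation favour closure. Neutral aprotic conditions preserve the silyl enol ether and the benzylic ether, and the C4 oxygen arrives without later oxidation.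

Step 14
Reactants: 19 {[(2R,6S)-2-[(1S)-1-(benzyloxy)-2-[4-(benzyloxy)phenyl]ethyl]-6-[4-(benzyloxy)-3-methoxyphenyl]-3,6-dihydro-2H-pyran-4-yl]oxy}triethylsilane
Product: 20 (2S,6R)-2-[4-(benzyloxy)-3-methoxyphenyl]-6-[(1S)-1-(benzyloxy)-2-[4-(benzyloxy)phenyl]ethyl]oxan-4-one
Conditions: 0.5 M aq. HCl, THF, 0 °C, short contact
Reagents that add atoms: none
Why: Acid hydrolysis of the silyl enol ether (protonation at C3, loss of silanol) unveils the C4 ketone; brief exposure at 0 °C should avoid ionising the benzylic C2–O1 bond, and any ring opening and re-closure at C2 would in any case lead back to the diequatorial cis isomer.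

Step 15
Reactants: 20 (2S,6R)-2-[4-(benzyloxy)-3-methoxyphenyl]-6-[(1S)-1-(benzyloxy)-2-[4-(benzyloxy)phenyl]ethyl]oxan-4-one
Product: 21 (2S,6R)-2-(4-hydroxy-3-methoxyphenyl)-6-[(1S)-1-hydroxy-2-(4-hydroxyphenyl)ethyl]oxan-4-one
Conditions: H2 (1 atm), 10% Pd/C, EtOAc–EtOH, rt
Reagents that add atoms: none
Why: Heterogeneous hydrogenolysis removes the two aryl benzyl ethers and the secondary alkyl benzyl ether; the ring C2–O1 bond, a cyclic dialkyl ether, is expected to cleave much more slowly, and the aliphatic ketone is not reduced under these conditions.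

## Compound list

1 | ferulic acid | COc1cc(/C=C/C(=O)O)ccc1O | starting material
2 | benzyl (2E)-3-[4-(benzyloxy)-3-methoxyphenyl]prop-2-enoate | COc1cc(/C=C/C(=O)OCc2ccccc2)ccc1OCc1ccccc1 | intermediate
3 | (2E)-3-[4-(benzyloxy)-3-methoxyphenyl]prop-2-en-1-ol | COc1cc(/C=C/CO)ccc1OCc1ccccc1 | intermediate
4 | tert-butyl (2E)-3-[4-(benzyloxy)-3-methoxyphenyl]prop-2-en-1-yl carbonate | COc1cc(/C=C/COC(=O)OC(C)(C)C)ccc1OCc1ccccc1 | intermediate
5 | 2-[4-(benzyloxy)phenyl]ethanol | OCCc1ccc(OCc2ccccc2)cc1 | starting material
6 | 2-[4-(benzyloxy)phenyl]acetaldehyde | O=CCc1ccc(OCc2ccccc2)cc1 | intermediate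
7 | rac-1-[4-(benzyloxy)phenyl]but-3-en-2-ol | C=CC(O)Cc1ccc(OCc2ccccc2)cc1 | intermediate
8 | (1S)-2-[4-(benzyloxy)phenyl]-1-[(2R)-oxiran-2-yl]ethan-1-ol | O[C@@H](Cc1ccc(OCc2ccccc2)cc1)[C@H]1CO1 | intermediate
9 | (2R)-2-[(1S)-1-(benzyloxy)-2-[4-(benzyloxy)phenyl]ethyl]oxirane | C(O[C@@H](Cc1ccc(OCc2ccccc2)cc1)[C@H]1CO1)c1ccccc1 | intermediate
10 | ethynyltrimethylsilane | C#C[Si](C)(C)C | starting material
11 | lithium (trimethylsilyl)acetylide (formed in the flask) | [Li]C#C[Si](C)(C)C | intermediate
12 | (2S,3R)-2-(benzyloxy)-1-[4-(benzyloxy)phenyl]-6-(trimethylsilyl)hex-5-yn-3-ol | C[Si](C)(C)C#CC[C@@H](O)[C@@H](OCc1ccccc1)Cc1ccc(OCc2ccccc2)cc1 | intermediate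
13 | lithium alkoxide ROLi of 12 (formed in the flask) | C[Si](C)(C)C#CC[C@@H](O[Li])[C@@H](OCc1ccccc1)Cc1ccc(OCc2ccccc2)cc1 | intermediate
14 | copper alkoxide ROCu of 12 (formed in the flask) | C[Si](C)(C)C#CC[C@@H](O[Cu])[C@@H](OCc1ccccc1)Cc1ccc(OCc2ccccc2)cc1 | intermediate
15 | trimethyl[(4R,5S)-5-(benzyloxy)-4-{[(1S)-1-[4-(benzyloxy)-3-methoxyphenyl]prop-2-en-1-yl]oxy}-6-[4-(benzyloxy)phenyl]hex-1-yn-1-yl]silane | COc1cc([C@H](C=C)O[C@H](CC#C[Si](C)(C)C)[C@@H](OCc2ccccc2)Cc2ccc(OCc3ccccc3)cc2)ccc1OCc1ccccc1 | intermediate
16 | 1-(benzyloxy)-4-[(1S)-1-{[(2S,3R)-2-(benzyloxy)-1-[4-(benzyloxy)phenyl]hex-5-yn-3-yl]oxy}prop-2-en-1-yl]-2-methoxybenzene | COc1cc([C@H](C=C)O[C@H](CC#C)[C@@H](OCc2ccccc2)Cc2ccc(OCc3ccccc3)cc2)ccc1OCc1ccccc1 | intermediate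
17 | (4R,5S)-5-(benzyloxy)-4-{[(1S)-1-[4-(benzyloxy)-3-methoxyphenyl]prop-2-en-1-yl]oxy}-6-[4-(benzyloxy)phenyl]hexan-2-one | COc1cc([C@H](C=C)O[C@H](CC(C)=O)[C@@H](OCc2ccccc2)Cc2ccc(OCc3ccccc3)cc2)ccc1OCc1ccccc1 | intermediate
18 | {[(4R,5S)-5-(benzyloxy)-4-{[(1S)-1-[4-(benzyloxy)-3-methoxyphenyl]prop-2-en-1-yl]oxy}-6-[4-(benzyloxy)phenyl]hex-1-en-2-yl]oxy}triethylsilane | COc1cc([C@H](C=C)O[C@H](CC(=C)O[Si](CC)(CC)CC)[C@@H](OCc2ccccc2)Cc2ccc(OCc3ccccc3)cc2)ccc1OCc1ccccc1 | intermediate
19 | {[(2R,6S)-2-[(1S)-1-(benzyloxy)-2-[4-(benzyloxy)phenyl]ethyl]-6-[4-(benzyloxy)-3-methoxyphenyl]-3,6-dihydro-2H-pyran-4-yl]oxy}triethylsilane | COc1cc([C@@H]2C=C(O[Si](CC)(CC)CC)C[C@H]([C@@H](OCc3ccccc3)Cc3ccc(OCc4ccccc4)cc3)O2)ccc1OCc1ccccc1 | intermediate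
20 | (2S,6R)-2-[4-(benzyloxy)-3-methoxyphenyl]-6-[(1S)-1-(benzyloxy)-2-[4-(benzyloxy)phenyl]ethyl]oxan-4-one | COc1cc([C@@H]2CC(=O)C[C@H]([C@@H](OCc3ccccc3)Cc3ccc(OCc4ccccc4)cc3)O2)ccc1OCc1ccccc1 | intermediate
21 | (2S,6R)-2-(4-hydroxy-3-methoxyphenyl)-6-[(1S)-1-hydroxy-2-(4-hydroxyphenyl)ethyl]oxan-4-one | COc1cc([C@@H]2CC(=O)C[C@H]([C@@H](O)Cc3ccc(O)cc3)O2)ccc1O | target

## Step count and risks

Total: 15 steps. Longest linear sequence: 12 steps (5 to 21, steps 4–15). The ring A branch (1 to 4, steps 1–3) joins at step 9.

**Step 13 (key step).** The most likely failure is non-productive methylidene transfer to the enol ether, which parks the catalyst as an oxygen-stabilised ruthenium carbene. With the cycle stalled, ruthenium hydride species can migrate the C2 vinyl double bond along the allylic ether, and adventitious acid can hydrolyse the enol ether back to 17. The fallback leaves the enol ether out of the metathesis and adds the C4 oxygen afterwards. It sets out from epoxide 9, which is opened with CH2=CHMgBr and catalytic CuI to give (2S,3R)-2-(benzyloxy)-1-[4-(benzyloxy)phenyl]hex-5-en-3-ol F1. Etherification with carbonate 4 under the conditions of step 9 gives 1-(benzyloxy)-4-[(1S)-1-{[(2S,3R)-2-(benzyloxy)-1-[4-(benzyloxy)phenyl]hex-5-en-3-yl]oxy}prop-2-en-1-yl]-2-methoxybenzene F2. Ring-closing metathesis of its two monosubstituted alkenes with the same ruthenium catalyst gives (2R,6S)-2-[(1S)-1-(benzyloxy)-2-[4-(benzyloxy)phenyl]ethyl]-6-[4-(benzyloxy)-3-methoxyphenyl]-3,6-dihydro-2H-pyran F3. Wacker oxidation (PdCl2, CuCl, O2, DMF–H2O), in which the allylic C2–O1 bond should direct oxygen to the remote alkene carbon C4, returns to the route at ketone 20. The price is that the regiochemical question at C4 comes back.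

**Step 9.** A hindered secondary alkoxide may attack the allyl–iridium intermediate slowly. The carbonate would then be consumed by other paths (linear ether, tert-butyl ether, diene formation), or control at C2 would be incomplete where catalyst and substrate are mismatched. The fallback gives up catalyst control and makes the same bond through an oxocarbenium ion. It sets out from alcohol 12, which is condensed with 4-(benzyloxy)-3-methoxybenzaldehyde and 1H-benzotriazole (TsOH cat., toluene, azeotropic water removal) to the N,O-acetal 1-{[4-(benzyloxy)-3-methoxyphenyl]{[(2S,3R)-2-(benzyloxy)-1-[4-(benzyloxy)phenyl]-6-(trimethylsilyl)hex-5-yn-3-yl]oxy}methyl}-1H-benzotriazole F4. Displacement of the benzotriazolyl group by CH2=CHMgBr gives 15 together with its epimer at the allylic ether carbon, trimethyl[(4R,5S)-5-(benzyloxy)-4-{[(1R)-1-[4-(benzyloxy)-3-methoxyphenyl]prop-2-en-1-yl]oxy}-6-[4-(benzyloxy)phenyl]hex-1-yn-1-yl]silane F5. Chromatographic separation returns to the route at 15.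

**Step 11.** The gold-activated alkyne may be intercepted within the molecule before water arrives. The ether oxygen could add with transfer of the stabilised 1-arylallyl group, or the C2 vinyl group could enter an enyne cycloisomerisation. The fallback avoids π-acid activation altogether. It sets out from alkyne 16, which undergoes Markovnikov hydrosilylation with BnMe2SiH and [Cp*Ru(MeCN)3]PF6 to give benzyl[(4R,5S)-5-(benzyloxy)-4-{[(1S)-1-[4-(benzyloxy)-3-methoxyphenyl]prop-2-en-1-yl]oxy}-6-[4-(benzyloxy)phenyl]hex-1-en-2-yl]dimethylsilane F6. Tamao–Fleming oxidation (Bu4NF; then H2O2, KHCO3, MeOH–THF) converts the vinylsilane into the methyl ketone and returns to the route at 17.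

**Step 15.** The slow cleavage of the alkyl benzyl ether at C1' gives time for reductive opening of the benzylic ring C2–O1 bond, which the electron-rich ring A makes more prone to hydrogenolysis. The fallback replaces reduction by Lewis acid cleavage. It sets out from 20, which is treated with BCl3 and pentamethylbenzene as benzyl cation scavenger in CH2Cl2 at −78 °C, and arrives directly at 21.

## Further compounds

F1 | step 13 | (2S,3R)-2-(benzyloxy)-1-[4-(benzyloxy)phenyl]hex-5-en-3-ol | C=CC[C@@H](O)[C@@H](OCc1ccccc1)Cc1ccc(OCc2ccccc2)cc1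
F2 | step 13 | 1-(benzyloxy)-4-[(1S)-1-{[(2S,3R)-2-(benzyloxy)-1-[4-(benzyloxy)phenyl]hex-5-en-3-yl]oxy}prop-2-en-1-yl]-2-methoxybenzene | COc1cc([C@H](C=C)O[C@H](CC=C)[C@@H](OCc2ccccc2)Cc2ccc(OCc3ccccc3)cc2)ccc1OCc1ccccc1
F3 | step 13 | (2R,6S)-2-[(1S)-1-(benzyloxy)-2-[4-(benzyloxy)phenyl]ethyl]-6-[4-(benzyloxy)-3-methoxyphenyl]-3,6-dihydro-2H-pyran | COc1cc([C@@H]2C=CC[C@H]([C@@H](OCc3ccccc3)Cc3ccc(OCc4ccccc4)cc3)O2)ccc1OCc1ccccc1
F4 | step 9 | 1-{[4-(benzyloxy)-3-methoxyphenyl]{[(2S,3R)-2-(benzyloxy)-1-[4-(benzyloxy)phenyl]-6-(trimethylsilyl)hex-5-yn-3-yl]oxy}methyl}-1H-benzotriazole (both epimers at the N,O-acetal carbon) | COc1cc(C(n2nnc3ccccc32)O[C@H](CC#C[Si](C)(C)C)[C@@H](OCc2ccccc2)Cc2ccc(OCc3ccccc3)cc2)ccc1OCc1ccccc1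
F5 | step 9 | trimethyl[(4R,5S)-5-(benzyloxy)-4-{[(1R)-1-[4-(benzyloxy)-3-methoxyphenyl]prop-2-en-1-yl]oxy}-6-[4-(benzyloxy)phenyl]hex-1-yn-1-yl]silane | COc1cc([C@@H](C=C)O[C@H](CC#C[Si](C)(C)C)[C@@H](OCc2ccccc2)Cc2ccc(OCc3ccccc3)cc2)ccc1OCc1ccccc1
F6 | step 11 | benzyl[(4R,5S)-5-(benzyloxy)-4-{[(1S)-1-[4-(benzyloxy)-3-methoxyphenyl]prop-2-en-1-yl]oxy}-6-[4-(benzyloxy)phenyl]hex-1-en-2-yl]dimethylsilane | COc1cc([C@H](C=C)O[C@H](CC(=C)[Si](C)(C)Cc2ccccc2)[C@@H](OCc2ccccc2)Cc2ccc(OCc3ccccc3)cc2)ccc1OCc1ccccc1
F0 | step 15 | none | none
A1 | alternative 1 | furan | c1ccoc1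
A2 | alternative 1 | 1,1,3,3-tetrabromoacetone | BrC(Br)C(=O)C(Br)Br
A3 | alternative 1 | meso-(1R,5S)-8-oxabicyclo[3.2.1]oct-6-en-3-one | O=C1C[C@H]2C=C[C@@H](C1)O2
A4 | alternative 2 | (5R,6R)-5-[4-(benzyloxy)-3-methoxyphenyl]-6-ethenyl-1,4-dioxan-2-one (trans) | COc1cc([C@H]2OCC(=O)O[C@@H]2C=C)ccc1OCc1ccccc1
A5 | alternative 2 | (2R,6S)-6-[4-(benzyloxy)-3-methoxyphenyl]-3,6-dihydro-2H-pyran-2-carboxylic acid (cis) | COc1cc([C@@H]2C=CC[C@H](C(=O)O)O2)ccc1OCc1ccccc1
A6 | alternative 3 | 2-(tert-butyldimethylsilyl)-1,3-dithiane | CC(C)(C)[Si](C)(C)C1SCCCS1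
A7 | alternative 3 | 2-[4-(benzyloxy)-3-methoxyphenyl]oxirane (racemic) | COc1cc(C2CO2)ccc1OCc1ccccc1
A8 | alternative 3 | 2-{2-[4-(benzyloxy)-3-methoxyphenyl]-2-[(tert-butyldimethylsilyl)oxy]ethyl}-2-[(2R,3S)-3-(benzyloxy)-4-[4-(benzyloxy)phenyl]-2-hydroxybutyl]-1,3-dithiane (both epimers at the silyloxy carbon) | COc1cc(C(O[Si](C)(C)C(C)(C)C)CC2(SCCCS2)C[C@@H](O)[C@@H](OCc2ccccc2)Cc2ccc(OCc3ccccc3)cc2)ccc1OCc1ccccc1
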